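**Retrosynthetic overview**
- The target, (4R)-5,7-dihydroxy-8-[3-(4-hydroxyphenyl)propanoyl]-4-phenylchroman-2-one, is traced back through cleavage of three methyl ethers and lactonisation of a tert-butyl ester onto the C8a phenol.
- The strategy rests on one feature: the lactone oxygen O1 on C8a and the ketone carbon on C8 are ortho neighbours on ring A, with the C7 oxygen on the other side of C8. Both bonds (O1–C8a and C8–acyl) are cut together, as the insertion of a C8–C8a aryne into the C–O bond of 3-(4-methoxyphenyl)propanoic acid.
- The aryne comes from a 2-(trimethylsilyl)aryl triflate, made from the ring-opened phenol by ortho-bromination, O-silylation, O→C silyl shift and triflation.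
- The C4 stereocentre comes from a copper hydride asymmetric conjugate reduction of the Pechmann coumarin built from 3,5-dimethoxyphenol and ethyl benzoylacetate.
- Ring order: ring A is bought; the pyranone ring is made first (Pechmann), opened to free the phenol, and closed again after the aryne step.

Key step: step 7

Assumption on the chemistry: the facial sense of the copper hydride reduction on this peri-substituted coumarin is not taken for granted. The route is written with (R)-DTBM-SEGPHOS; the configuration of the first batch is to be assigned (the bromophenol of step 4 carries a heavy atom for X-ray analysis), and the (S)-ligand is used instead if the opposite sense is found. Ring positions are given in chroman-2-one numbering throughout, also for the open-chain intermediates.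

**Route**

Step 1
Reactants: 1 3,5-dimethoxyphenol; 2 ethyl benzoylacetate
Product: 3 5,7-dimethoxy-4-phenyl-2H-chromen-2-one
Conditions: CF3CO2H (neat), rt → 60 °C
Reagents that add atoms: none
Why: Pechmann condensation, in which acid-promoted transesterification, intramolecular Friedel–Crafts attack of the doubly activated phenol on the benzoyl carbonyl and dehydration give the 4-phenylcoumarin, the symmetry of 1 allowing only one regiochemical outcome.

Step 2
Reactants: 3 5,7-dimethoxy-4-phenyl-2H-chromen-2-one
Product: 4 (4R)-5,7-dimethoxy-4-phenylchroman-2-one
Conditions: Cu(OAc)2·H2O (3 mol%), (R)-DTBM-SEGPHOS (3 mol%), HSiMe(OEt)2 (1.5 equiv), t-BuOH (2 equiv), toluene, 0 °C → rt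
Reagents that add atoms: none
Why: Copper hydride asymmetric conjugate reduction, in which the bisphosphine-ligated Cu–H delivers hydride to C4 of the unsaturated lactone on the face left open by the chiral ligand and so sets C4, while t-BuOH protonates the copper enolate and the silane, kept near stoichiometric to avoid reduction to the lactol, regenerates Cu–H.

Step 3
Reactants: 4 (4R)-5,7-dimethoxy-4-phenylchroman-2-one
Product: 5 tert-butyl (3R)-3-(2-hydroxy-4,6-dimethoxyphenyl)-3-phenylpropanoate
Conditions: KOtBu (1.2 equiv), t-BuOH/THF, 0 °C → rt; then AcOH
Reagents that add atoms: potassium tert-butoxide, CC(C)(C)[O-].[K+]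
Why: Alkoxide ring opening (transesterification) of the aryl lactone, which is downhill because tert-butoxide is exchanged for the much weaker base phenoxide, and which leaves C4 alone because its C–H is not acidic enough for this base at 0 °C.

Step 4
Reactants: 5 tert-butyl (3R)-3-(2-hydroxy-4,6-dimethoxyphenyl)-3-phenylpropanoate
Product: 6 tert-butyl (3R)-3-(3-bromo-2-hydroxy-4,6-dimethoxyphenyl)-3-phenylpropanoate
Conditions: NBS (1.0 equiv), i-Pr2NH (10 mol%), CH2Cl2, −78 → 0 °C
Reagents that add atoms: N-bromosuccinimide, O=C1CCC(=O)N1Br
Why: Amine-catalysed ortho-bromination of a phenol (electrophilic aromatic substitution), in which the N-bromoamine formed in the flask is held by hydrogen bonding to the hydroxyl group and should deliver bromine to the only free ortho position (the future C8) in preference to the position para to the hydroxyl, which lies between two methoxy groups.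

Step 5
Reactants: 6 tert-butyl (3R)-3-(3-bromo-2-hydroxy-4,6-dimethoxyphenyl)-3-phenylpropanoate
Product: 7 tert-butyl (3R)-3-[3-bromo-4,6-dimethoxy-2-(trimethylsilyloxy)phenyl]-3-phenylpropanoate
Conditions: (Me3Si)2NH, cat. Me3SiCl, THF, 65 °C; volatiles removed, used crude
Reagents that add atoms: hexamethyldisilazane, C[Si](C)(C)N[Si](C)(C)C
Why: O-Silylation of the phenol by the disilazane, driven by loss of ammonia, gives the aryl trimethylsilyl ether needed for the silyl shift, and it is carried on crude because it is hydrolytically labile.

Step 6
Reactants: 7 tert-butyl (3R)-3-[3-bromo-4,6-dimethoxy-2-(trimethylsilyloxy)phenyl]-3-phenylpropanoate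
Product: 10 tert-butyl (3R)-3-[4,6-dimethoxy-2-(trifluoromethylsulfonyloxy)-3-(trimethylsilyl)phenyl]-3-phenylpropanoate, via aryllithium 8 (not isolated), via lithium phenoxide 9 (not isolated)
Conditions: n-BuLi (1.1 equiv), THF, −100 → −80 °C; then Tf2O (1.3 equiv), −100 → 0 °C
Reagents that add atoms: trifluoromethanesulfonic anhydride, O=S(=O)(OS(=O)(=O)C(F)(F)F)C(F)(F)F
Why: Bromine–lithium exchange at −100 °C should outrun attack of n-BuLi on the hindered tert-butyl ester, the aryllithium then takes the silyl group from the neighbouring oxygen in a 1,3 O→C shift (retro-Brook rearrangement) driven by formation of the lithium phenoxide, and triflic anhydride sulfonylates that phenoxide.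

Step 7
Reactants: 10 tert-butyl (3R)-3-[4,6-dimethoxy-2-(trifluoromethylsulfonyloxy)-3-(trimethylsilyl)phenyl]-3-phenylpropanoate; 11 3-(4-methoxyphenyl)propanoic acid
Product: 14 tert-butyl (3R)-3-[2-hydroxy-4,6-dimethoxy-3-[3-(4-methoxyphenyl)propanoyl]phenyl]-3-phenylpropanoate, via aryne 12 (not isolated), via aryl anion ester 13 (not isolated)
Conditions: 11 (1.3 equiv), CsF (4 equiv), THF, 125 °C (sealed tube); then aq. NH4Cl
Reagents that add atoms: none
Why: Fluoride attacks silicon in 10 and the aryl anion so formed expels triflate to give aryne 12; the cesium carboxylate of 11 adds through oxygen to the aryne carbon that becomes C8a, which places the negative charge on the future C8 beside the methoxy group (13), and this carbanion attacks the carbonyl of the new aryl ester through a four-membered transition state, so that the acyl group moves from oxygen to carbon and the C8a phenoxide is released (anionic Fries-type shift). The closest known reaction type is the fluoride-mediated insertion of arynes from 2-(trimethylsilyl)aryl triflates into the C–O bond of carboxylic acids, which gives ortho-hydroxyaryl ketones in hot THF. No ring is closed and no stereocentre is formed; the existing benzylic centre carries no leaving group and is not deprotonated by CsF, so it should pass unchanged. The step needs regioselective addition to an unsymmetrical aryne: the methoxy group on the carbon flanking the aryne withdraws inductively, makes the remote aryne carbon the electrophilic one and stabilises the anion developing beside it, and this bias is expected to outweigh the steric shielding of that remote carbon by the branched side chain because the attacking carboxylate oxygen is small. It also needs acyl transfer to outrun protonation of 13, which is served by the aprotic solvent, the high temperature and only a slight excess of the acid, while the tert-butyl ester is too hindered to act as a competing acyl acceptor.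

Step 8
Reactants: 14 tert-butyl (3R)-3-[2-hydroxy-4,6-dimethoxy-3-[3-(4-methoxyphenyl)propanoyl]phenyl]-3-phenylpropanoate
Product: 15 (4R)-5,7-dimethoxy-8-[3-(4-methoxyphenyl)propanoyl]-4-phenylchroman-2-one
Conditions: CF3CO2H/CH2Cl2 (1:3), 0 °C → rt
Reagents that add atoms: none
Why: Acidolysis of the tert-butyl ester with loss of isobutene, followed by acid-catalysed lactonisation of the acid onto the only free phenol, closes the six-membered aryl lactone, and any lactone already formed in step 7 converges on the same product.

Step 9
Reactants: 15 (4R)-5,7-dimethoxy-8-[3-(4-methoxyphenyl)propanoyl]-4-phenylchroman-2-one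
Product: 16 (4R)-5,7-dihydroxy-8-[3-(4-hydroxyphenyl)propanoyl]-4-phenylchroman-2-one
Conditions: BBr3 (8 equiv), CH2Cl2, −78 °C → rt; then ice-water, short cold work-up
Reagents that add atoms: none
Why: Lewis acid ether cleavage, in which BBr3 complexes each methoxy oxygen and bromide removes the methyl group by SN2 (the chelated C7 ether beside the ketone first), while the aryl lactone, whose aryl–oxygen bond bromide cannot attack, and the C4 centre should be left as they are, the quench being kept cold and short so that the lactone is not opened and reclosed on the C5 oxygen.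

**Compound list**

1 | 3,5-dimethoxyphenol | COc1cc(O)cc(OC)c1 | starting material
2 | ethyl benzoylacetate (ethyl 3-oxo-3-phenylpropanoate) | CCOC(=O)CC(=O)c1ccccc1 | starting material
3 | 5,7-dimethoxy-4-phenyl-2H-chromen-2-one | O=C1C=C(c2ccccc2)c2c(OC)cc(OC)cc2O1 | intermediate
4 | (4R)-5,7-dimethoxy-4-phenylchroman-2-one | O=C1C[C@H](c2ccccc2)c2c(OC)cc(OC)cc2O1 | intermediate
5 | tert-butyl (3R)-3-(2-hydroxy-4,6-dimethoxyphenyl)-3-phenylpropanoate | CC(C)(C)OC(=O)C[C@H](c1ccccc1)c1c(OC)cc(OC)cc1O | intermediate
6 | tert-butyl (3R)-3-(3-bromo-2-hydroxy-4,6-dimethoxyphenyl)-3-phenylpropanoate | CC(C)(C)OC(=O)C[C@H](c1ccccc1)c1c(OC)cc(OC)c(Br)c1O | intermediate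
7 | tert-butyl (3R)-3-[3-bromo-4,6-dimethoxy-2-(trimethylsilyloxy)phenyl]-3-phenylpropanoate | CC(C)(C)OC(=O)C[C@H](c1ccccc1)c1c(OC)cc(OC)c(Br)c1O[Si](C)(C)C | intermediate
8 | tert-butyl (3R)-3-[3-lithio-4,6-dimethoxy-2-(trimethylsilyloxy)phenyl]-3-phenylpropanoate (aryllithium, not isolated) | CC(C)(C)OC(=O)C[C@H](c1ccccc1)c1c(OC)cc(OC)c([Li])c1O[Si](C)(C)C | intermediate
9 | lithium 2-[(1R)-3-tert-butoxy-3-oxo-1-phenylpropyl]-3,5-dimethoxy-6-(trimethylsilyl)phenolate (not isolated) | CC(C)(C)OC(=O)C[C@H](c1ccccc1)c1c(OC)cc(OC)c([Si](C)(C)C)c1[O-].[Li+] | intermediate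
10 | tert-butyl (3R)-3-[4,6-dimethoxy-2-(trifluoromethylsulfonyloxy)-3-(trimethylsilyl)phenyl]-3-phenylpropanoate | CC(C)(C)OC(=O)C[C@H](c1ccccc1)c1c(OC)cc(OC)c([Si](C)(C)C)c1OS(=O)(=O)C(F)(F)F | intermediate
11 | 3-(4-methoxyphenyl)propanoic acid | COc1ccc(CCC(=O)O)cc1 | starting material
12 | tert-butyl (3R)-3-(2,3-didehydro-4,6-dimethoxyphenyl)-3-phenylpropanoate (aryne, not isolated) | CC(C)(C)OC(=O)C[C@H](c1ccccc1)C1=C(OC)C=C(OC)C#C1 | intermediate
13 | tert-butyl (3R)-3-[3-cesio-4,6-dimethoxy-2-[3-(4-methoxyphenyl)propanoyloxy]phenyl]-3-phenylpropanoate (aryl anion ester, not isolated) | CC(C)(C)OC(=O)C[C@H](c1ccccc1)c1c(OC)cc(OC)c([Cs])c1OC(=O)CCc1ccc(OC)cc1 | intermediate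
14 | tert-butyl (3R)-3-[2-hydroxy-4,6-dimethoxy-3-[3-(4-methoxyphenyl)propanoyl]phenyl]-3-phenylpropanoate | CC(C)(C)OC(=O)C[C@H](c1ccccc1)c1c(OC)cc(OC)c(C(=O)CCc2ccc(OC)cc2)c1O | intermediate
15 | (4R)-5,7-dimethoxy-8-[3-(4-methoxyphenyl)propanoyl]-4-phenylchroman-2-one | O=C1C[C@H](c2ccccc2)c2c(OC)cc(OC)c(C(=O)CCc3ccc(OC)cc3)c2O1 | intermediate
16 | (4R)-5,7-dihydroxy-8-[3-(4-hydroxyphenyl)propanoyl]-4-phenylchroman-2-one | O=C1C[C@H](c2ccccc2)c2c(O)cc(O)c(C(=O)CCc3ccc(O)cc3)c2O1 | target

**Step count**

Total steps: 9. Longest linear sequence: 9 steps (from 1 and 2 to 16); acid 11 enters in step 7.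

**Steps most likely to fail**

1. Step 7 (key step). Three processes could defeat it:
   - the carboxylate may add with the wrong orientation, because the electronically preferred aryne carbon is shielded by the branched side chain;
   - the aryl anion may be protonated before the acyl group migrates, leaving the O-aryl ester;
   - the aryne may be captured by the carbonyl oxygen of the neighbouring tert-butyl ester through a six-membered ring.

   Fallback, from 4 and 11, returning at 15: acid 11 is converted with oxalyl chloride and catalytic DMF in CH2Cl2 into 3-(4-methoxyphenyl)propanoyl chloride F1. Lactone 4 is then acylated with F1 and SnCl4 in CH2Cl2 at 0 °C (Friedel–Crafts acylation). Substitution is expected at C8, which is para to the C5 methoxy group and ortho to the C7 methoxy group, in preference to C6, which lies between two methoxy groups and has only the weakly donating lactone oxygen para to it. This should give 15 directly, and the route continues with step 9.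

2. Step 4. Bromination may take place para to the free hydroxyl group (between the two methoxy groups), or twice, instead of cleanly at the ortho position.

   Fallback, from 1, returning at 6: the bromine is introduced before the ring is built. Phenol 1 is brominated with NBS in CH2Cl2 at −78 °C, and 2-bromo-3,5-dimethoxyphenol F2 is separated from the para isomer at this cheap first stage. Pechmann condensation of F2 with 2 (CF3CO2H) can only close at the remaining ortho position and should give 8-bromo-5,7-dimethoxy-4-phenyl-2H-chromen-2-one F3. Copper hydride reduction under the conditions of step 2, to which an aryl bromide should be inert, should give (4R)-8-bromo-5,7-dimethoxy-4-phenylchroman-2-one F4. Opening with KOtBu as in step 3 then gives 6.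

3. Step 2. Hydride delivery may be slow or poorly face-selective, because the C5 methoxy group is peri to the twisted 4-phenyl group and crowds C4; the lactone may also be reduced further to the lactol.

   Fallback, from 1, returning at 4: phenol 1 and (E)-cinnamaldehyde are combined with a catalytic amount of α,α-diphenylprolinol trimethylsilyl ether (the enantiomer that leads to the 4R series) and benzoic acid in CH2Cl2 at 0 °C. Iminium activation, Friedel–Crafts alkylation ortho to the hydroxyl group and hemiacetal closure should give (4R)-5,7-dimethoxy-4-phenylchroman-2-ol F5 (both C2 epimers). Oxidation of the lactol with PhI(OAc)2 and catalytic TEMPO in CH2Cl2 gives 4. Lactol formed by over-reduction in step 2 can be returned to 4 by the same oxidation.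

**Further compounds**

F1 | step 7 | 3-(4-methoxyphenyl)propanoyl chloride | COc1ccc(CCC(=O)Cl)cc1
F2 | step 4 | 2-bromo-3,5-dimethoxyphenol | COc1cc(O)c(Br)c(OC)c1
F3 | step 4 | 8-bromo-5,7-dimethoxy-4-phenyl-2H-chromen-2-one | O=C1C=C(c2ccccc2)c2c(OC)cc(OC)c(Br)c2O1
F4 | step 4 | (4R)-8-bromo-5,7-dimethoxy-4-phenylchroman-2-one | O=C1C[C@H](c2ccccc2)c2c(OC)cc(OC)c(Br)c2O1
F5 | step 2 | (4R)-5,7-dimethoxy-4-phenylchroman-2-ol | OC1C[C@H](c2ccccc2)c2c(OC)cc(OC)cc2O1
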